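**The unit.** Percent of left-handed product per millimolar of free catalyst is what I compare, and I compare it at equal time. The flask and its two neighbours, eta and gamma, differ in the free catalyst charged.

the same everywhere: left-handed substrate 0.10 M; right-handed substrate 0.10 M

|  | solid reagent | free catalyst | remark |
|---|---|---|---|
| eta | 0.20 M | 0.13 mM | run made earlier |
| gamma | 0.20 M | 0.30 mM | run made earlier |
| flask | 0.200 M | 0.20 mM |  |

| run | time / min | left-handed product / % | left-handed substrate / % |
|---|---|---|---|
| eta | 0.200 | 1.2 | 48.2 |
| eta | 0.333 | 4.5 | 45.2 |
| eta | 0.667 | 7.3 | 42.7 |
| eta | 1.33 | 11.2 | 37.3 |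
| eta | 2.50 | 13.7 | 35.8 |
| gamma | 0.200 | 2.6 | 47.0 |
| gamma | 0.667 | 17.4 | 32.8 |
| gamma | 1.00 | 22.8 | 28.9 |
| gamma | 1.50 | 24.6 | 25.8 |
| gamma | 2.50 | 23.5 | 24.7 |

(standard deviation of a reading: 1 percentage point)

- free catalyst is single-handed; left-handed substrate and right-handed substrate are mirror images of each other, charged as a racemate, each of them at the stated concentration
- solid, in amounts per volume of the solution: solid reagent
- the numbers in the tables scatter by 1 percentage point (one standard deviation)
- at the start none of the solid reagent is in solution

1. apparent order in free catalyst when 5.0% of the left-handed substrate and right-handed substrate together are converted (percent change of the rate of making left-handed product for one percent more free catalyst charged)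

**Two neighbours.** At 0.667 min eta holds 7.3% of left-handed product and gamma holds 17.4%. The logarithm of that ratio over the logarithm of the catalyst ratio gives 1.04, my equal-clock order n, give or take 0.178. As a check, gamma's 2.6% at 0.200 min, scaled by n, gives 1.09% for eta, which reads 1.2%.

**The ends.** At 2.50 min the same ratio gives 0.645, with gamma at 23.5% and eta at 13.7%. Left-handed substrate remains in both, 24.7% in gamma and 35.8% in eta. If one solid reagent goes per left-handed product, gamma's left-handed product took 0.0470 M, less than the 0.20 M charged. So I suspect a second route that spends solid reagent without catalyst, with eta and gamma each stalling once that reagent is lost.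

**My number.** The level asked lies in the early stretch, so I commit to n, though it is read at equal time, not equal conversion. The forecast, higher than mine, gives 1.25, holding that “the catalyst must be dying”.

**The result.** The flask gives an apparent order of 0.93, within the scatter of n.

    free catalyst + left-handed substrate ⇌ catalyst intermediate A (K = 10.0 L mol⁻¹, k = 1410 L mol⁻¹ s⁻¹)
    free catalyst + right-handed substrate ⇌ catalyst intermediate B (K = 3.60 L mol⁻¹, k = 1190 L mol⁻¹ s⁻¹)
    partner + catalyst intermediate A → free catalyst + left-handed product (k = 188 L mol⁻¹ s⁻¹)
    partner + catalyst intermediate B → free catalyst + right-handed product (k = 92.7 L mol⁻¹ s⁻¹)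
    solid reagent ⇌ partner, rate k5*(cs5 - [partner]) while solid is left; crystals form when [partner] > cs5 (solubility = 0.0620 M, k = 0.186 s⁻¹)
    2 partner → self-condensation product (k = 0.840 L mol⁻¹ s⁻¹)

**The flask.** Gamma's 22.8% at 1.00 min, scaled to this flask's catalyst by n, gives 15.0%, and the flask holds 15.4% at 1.00 min. In the flask, half of the self-condensation turnover up to 2.00 min is done by 0.506 min, sooner than the 0.80 min half-life of partner by the step to left-handed product at 0.335 min. At 2.00 min the flask holds 0.0759 M of self-condensation product, its solid reagent, the limiting reagent, stands at 0% of its own charge, and 63% of the left-handed substrate charged is left.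

(The data are calculated with made-up constants; the scatter is artificial.)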